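**Retrosynthetic overview**
- The target is a linear pentamer A–O–B–O–C–O–D–O–E of purchased benzene rings. No ring is constructed; the rings are joined in the order A–B, B–C, D–E, C–D, and twelve methyl ethers are cleaved last.
- The strategy rests on ring C: it carries oxygen on three neighbouring carbons, C1–O (to ring B), C2–O (to ring D) and C3–OH, plus C5–OH. C1 and C2 are the positions at which a nucleophile and an electrophile add across a 3-alkoxyaryne.
- Key disconnection: the ring B O–C1 bond and a C2–I bond are formed together from the AB phenoxide, 3,5-dimethoxybenzyne and an iodine donor.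
- C2–I is then converted to C2–OH, and the C2–O–ring D bond is made by copper coupling with a preformed DE aryl bromide.
- The aryne precursor comes from 3,5-dimethoxyphenol by carbamate-directed ortho-silylation; the AB phenol and the DE bromide both come from 4-bromo-2,6-dimethoxyphenol.

Key step: step 7

Assumption: rings are lettered A to E from the 2,4,6-trihydroxyphenoxy end to the 3,4,5-trihydroxyphenoxy end; the target has no stereocentre; 2,4,6-trimethoxyphenol 11 and boronic acid 21 are taken as catalogue compounds.

**Route**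

Step 1
Reactants: 1 3,5-dimethoxyphenol
Product: 2 3,5-dimethoxyphenyl N-isopropylcarbamate
Conditions: i-PrNCO, Et3N (cat.), CH2Cl2, rt
Reagents that add atoms: isopropyl isocyanate, CC(C)N=C=O
Why: Amine-catalysed addition of the phenol O–H across the isocyanate (carbamoylation) should be clean for an unhindered phenol and installs the group that later directs metalation.

Step 2
Reactants: 2 3,5-dimethoxyphenyl N-isopropylcarbamate
Product: 6 3,5-dimethoxy-2-(trimethylsilyl)phenyl N-isopropylcarbamate, via N-silyl carbamate 3 (not isolated), via aryllithium 4 (not isolated), via C-silyl N-silyl carbamate 5 (not isolated)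
Conditions: TBSOTf, TMEDA, Et2O, 0 °C to rt; n-BuLi (2 equiv), TMEDA, −78 °C; TMSCl, −78 °C to rt; sat. aq. NH4Cl
Reagents that add atoms: chlorotrimethylsilane, C[Si](C)(C)Cl
Why: Directed ortho-metalation: N-silylation in the flask masks the carbamate N–H, n-BuLi/TMEDA lithiates C2 between the carbamate oxygen and a methoxy group (C2 and C6 are equivalent, and the carbamate outranks the two methoxy groups that flank C4), and TMSCl traps the aryllithium at −78 °C before an anionic Fries shift can set in; the mild work-up removes the N-silyl group without acid that would protodesilylate the electron-rich arylsilane.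

Step 3
Reactants: 6 3,5-dimethoxy-2-(trimethylsilyl)phenyl N-isopropylcarbamate
Product: 8 3,5-dimethoxy-2-(trimethylsilyl)phenyl trifluoromethanesulfonate, via silyl phenol 7 (not isolated)
Conditions: DBU, Et2NH, MeCN, 40 °C; then PhNTf2, rt
Reagents that add atoms: N-phenylbis(trifluoromethanesulfonimide), O=S(=O)(N(c1ccccc1)S(=O)(=O)C(F)(F)F)C(F)(F)F
Why: E1cB cleavage of the N-monoalkyl carbamate (DBU removes N–H, isopropyl isocyanate is expelled and scavenged by diethylamine) frees the ortho-silyl phenoxide, which is O-triflated in the same flask under non-acidic conditions that spare the aryl–silicon bond.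

Step 4
Reactants: 9 4-bromo-2,6-dimethoxyphenol
Product: 10 2-(benzyloxy)-5-bromo-1,3-dimethoxybenzene
Conditions: BnBr, K2CO3, DMF, rt
Reagents that add atoms: benzyl bromide, BrCc1ccccc1
Why: Williamson ether synthesis (SN2 of the phenoxide on benzyl bromide) masks the phenol as a benzyl ether that can later be removed without touching methyl ethers.

Step 5
Reactants: 10 2-(benzyloxy)-5-bromo-1,3-dimethoxybenzene, 11 2,4,6-trimethoxyphenol
Product: 12 2-(benzyloxy)-1,3-dimethoxy-5-(2,4,6-trimethoxyphenoxy)benzene
Conditions: CuI (10 mol%), picolinic acid (20 mol%), K3PO4, DMSO, 90 °C, Ar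
Reagents that add atoms: none
Why: Ligand-accelerated Ullmann diaryl ether synthesis tolerates 2,6-disubstituted phenols when the aryl bromide has free ortho positions, as it has here, and the inert atmosphere protects the oxidisable phenol.

Step 6
Reactants: 12 2-(benzyloxy)-1,3-dimethoxy-5-(2,4,6-trimethoxyphenoxy)benzene
Product: 13 2,6-dimethoxy-4-(2,4,6-trimethoxyphenoxy)phenol (AB phenol)
Conditions: H2 (1 atm), Pd/C (10% palladium on carbon), EtOAc/MeOH, rt
Reagents that add atoms: none
Why: Catalytic hydrogenolysis cleaves only the benzylic C–O bond; methyl and diaryl ethers are inert.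

Step 7
Reactants: 13 2,6-dimethoxy-4-(2,4,6-trimethoxyphenoxy)phenol, 8 3,5-dimethoxy-2-(trimethylsilyl)phenyl trifluoromethanesulfonate
Product: 17 1-[2,6-dimethoxy-4-(2,4,6-trimethoxyphenoxy)phenoxy]-2-iodo-3,5-dimethoxybenzene (ABC iodide), via potassium phenoxide 14 (not isolated), via 3,5-dimethoxybenzyne 15 (not isolated), via C2 aryl anion 16 (not isolated)
Conditions: KH (1.0 equiv), THF, 0 °C; then 18-crown-6, KF, (CF3)2CFI (3 equiv), 8 (1.5 equiv, slow addition), THF, 0 °C to rt, dark, Ar
Reagents that add atoms: heptafluoro-2-iodopropane, FC(F)(F)C(F)(I)C(F)(F)F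
Why: Proposed new method: fluoride-induced 1,2-elimination of 8 releases aryne 15, phenoxide 14 (made with KH so that no conjugate acid stays in the flask) adds through oxygen to C1, and the C2 aryl anion 16 takes iodine from the perfluoroalkyl iodide by halogen–metal exchange, so the B–O–C1 and C2–I bonds should form in one operation. The closest known reaction types are three-component aryne couplings in which a heteroatom nucleophile adds and the aryl anion is trapped by a halogen donor or by CO2, and the metal-free O-arylation of 2,6-disubstituted phenols by arynes; the pairing of a phenoxide with an iodine donor is untested. No ring is closed and no stereocentre is formed. The step needs attack at C1 rather than C2: the inductively withdrawing C3 methoxy group distorts the aryne so that C1 is the more electrophilic carbon and the charge develops at C2 beside oxygen, an effect that outweighs the weak opposite bias of the C5 methoxy group and is reinforced by the bulk of 14. It also needs O- rather than C-arylation, secured because both ortho positions and the para position of the phenoxide ring are substituted, and iodination rather than protonation, secured by the aprotic medium (no amine, alcohol or nitrile) and the excess of iodine donor. The spent donor anion (CF3)2CF− is non-basic and sheds gaseous hexafluoropropene, and the fluoride it returns sustains aryne formation.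

Step 8
Reactants: 17 1-[2,6-dimethoxy-4-(2,4,6-trimethoxyphenoxy)phenoxy]-2-iodo-3,5-dimethoxybenzene
Product: 20 2-[2,6-dimethoxy-4-(2,4,6-trimethoxyphenoxy)phenoxy]-4,6-dimethoxyphenol (ABC phenol), via arylmagnesium chloride 18 (not isolated), via dimethyl arylboronate 19 (not isolated)
Conditions: i-PrMgCl·LiCl, THF, −20 to 0 °C; B(OMe)3, −20 °C to rt; 30% aq. H2O2, aq. NaOH, 0 °C
Reagents that add atoms: hydrogen peroxide, OO
Why: Iodine–magnesium exchange is fast for an aryl iodide flanked by two oxygen substituents, the arylmagnesium is borylated by trimethyl borate, and alkaline peroxide oxidation (1,2-aryl shift from boron to oxygen) at 0 °C should outrun protodeboronation of the 2,6-dioxygenated arylboron species.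

Step 9
Reactants: 9 4-bromo-2,6-dimethoxyphenol, 21 3,4,5-trimethoxyphenylboronic acid
Product: 22 5-bromo-1,3-dimethoxy-2-(3,4,5-trimethoxyphenoxy)benzene (DE bromide)
Conditions: Cu(OAc)2 (1 equiv), pyridine, 4 Å MS, CH2Cl2, dry air, rt
Reagents that add atoms: none
Why: Chan–Lam–Evans oxidative coupling at room temperature arylates 2,6-disubstituted phenols with unhindered arylboronic acids and leaves the aryl bromide untouched, air acting as terminal oxidant that returns copper to the divalent state.

Step 10
Reactants: 20 2-[2,6-dimethoxy-4-(2,4,6-trimethoxyphenoxy)phenoxy]-4,6-dimethoxyphenol, 22 5-bromo-1,3-dimethoxy-2-(3,4,5-trimethoxyphenoxy)benzene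
Product: 23 1-[2,6-dimethoxy-4-(2,4,6-trimethoxyphenoxy)phenoxy]-2-[3,5-dimethoxy-4-(3,4,5-trimethoxyphenoxy)phenoxy]-3,5-dimethoxybenzene (dodecamethyl ether of the target)
Conditions: CuI (20 mol%), picolinic acid (40 mol%), K3PO4, DMSO, 100 °C, Ar
Reagents that add atoms: none
Why: Ullmann diaryl ether synthesis of the same type as step 5: the hindered partner is the phenol, while bromide 22 is unsubstituted at both ortho positions, the arrangement that copper/picolinic acid catalysis tolerates best.

Step 11
Reactants: 23 dodecamethyl ether of the target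
Product: 24 5-[2,6-dihydroxy-4-(2,4,6-trihydroxyphenoxy)phenoxy]-4-[3,5-dihydroxy-4-(3,4,5-trihydroxyphenoxy)phenoxy]benzene-1,3-diol (CNP0227069.0)
Conditions: BBr3 (excess), CH2Cl2, −78 °C to rt; then MeOH, H2O, 0 °C, under Ar
Reagents that add atoms: none
Why: Lewis acid-mediated ether cleavage: BBr3 binds each methoxy oxygen and bromide removes the methyl group by SN2, whereas diaryl ether C–O bonds offer no sp3 carbon and should survive; degassed work-up protects the air-sensitive polyphenol.

**Compound list**
1 | 3,5-dimethoxyphenol | COc1cc(O)cc(OC)c1 | starting material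
2 | 3,5-dimethoxyphenyl N-isopropylcarbamate | COc1cc(OC)cc(OC(=O)NC(C)C)c1 | intermediate
3 | 3,5-dimethoxyphenyl N-(tert-butyldimethylsilyl)-N-isopropylcarbamate (not isolated) | COc1cc(OC)cc(OC(=O)N(C(C)C)[Si](C)(C)C(C)(C)C)c1 | intermediate
4 | C2 aryllithium of 3 (not isolated) | [Li]c1c(OC)cc(OC)cc1OC(=O)N(C(C)C)[Si](C)(C)C(C)(C)C | intermediate
5 | 3,5-dimethoxy-2-(trimethylsilyl)phenyl N-(tert-butyldimethylsilyl)-N-isopropylcarbamate (not isolated) | COc1cc(OC)c([Si](C)(C)C)c(OC(=O)N(C(C)C)[Si](C)(C)C(C)(C)C)c1 | intermediate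
6 | 3,5-dimethoxy-2-(trimethylsilyl)phenyl N-isopropylcarbamate | COc1cc(OC)c([Si](C)(C)C)c(OC(=O)NC(C)C)c1 | intermediate
7 | 3,5-dimethoxy-2-(trimethylsilyl)phenol (present as its amidinium phenoxide, not isolated) | COc1cc(O)c([Si](C)(C)C)c(OC)c1 | intermediate
8 | 3,5-dimethoxy-2-(trimethylsilyl)phenyl trifluoromethanesulfonate | COc1cc(OC)c([Si](C)(C)C)c(OS(=O)(=O)C(F)(F)F)c1 | intermediate
9 | 4-bromo-2,6-dimethoxyphenol | COc1cc(Br)cc(OC)c1O | starting material
10 | 2-(benzyloxy)-5-bromo-1,3-dimethoxybenzene | COc1cc(Br)cc(OC)c1OCc1ccccc1 | intermediate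
11 | 2,4,6-trimethoxyphenol | COc1cc(OC)c(O)c(OC)c1 | starting material
12 | 2-(benzyloxy)-1,3-dimethoxy-5-(2,4,6-trimethoxyphenoxy)benzene | COc1cc(OC)c(Oc2cc(OC)c(OCc3ccccc3)c(OC)c2)c(OC)c1 | intermediate
13 | 2,6-dimethoxy-4-(2,4,6-trimethoxyphenoxy)phenol (AB phenol) | COc1cc(OC)c(Oc2cc(OC)c(O)c(OC)c2)c(OC)c1 | intermediate
14 | potassium 2,6-dimethoxy-4-(2,4,6-trimethoxyphenoxy)phenoxide (not isolated) | COc1cc(OC)c(Oc2cc(OC)c([O-])c(OC)c2)c(OC)c1.[K+] | intermediate
15 | 3,5-dimethoxybenzyne (not isolated) | COC1=CC(OC)=CC#C1 | intermediate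
16 | C2 aryl potassium adduct of 14 and 15 (not isolated) | COc1cc(OC)c([K])c(Oc2c(OC)cc(Oc3c(OC)cc(OC)cc3OC)cc2OC)c1 | intermediate
17 | 1-[2,6-dimethoxy-4-(2,4,6-trimethoxyphenoxy)phenoxy]-2-iodo-3,5-dimethoxybenzene (ABC iodide) | COc1cc(OC)c(I)c(Oc2c(OC)cc(Oc3c(OC)cc(OC)cc3OC)cc2OC)c1 | intermediate
18 | arylmagnesium chloride from 17 (not isolated) | COc1cc(OC)c([Mg]Cl)c(Oc2c(OC)cc(Oc3c(OC)cc(OC)cc3OC)cc2OC)c1 | intermediate
19 | dimethyl arylboronate from 18 (not isolated) | COB(OC)c1c(OC)cc(OC)cc1Oc1c(OC)cc(Oc2c(OC)cc(OC)cc2OC)cc1OC | intermediate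
20 | 2-[2,6-dimethoxy-4-(2,4,6-trimethoxyphenoxy)phenoxy]-4,6-dimethoxyphenol (ABC phenol) | COc1cc(OC)c(O)c(Oc2c(OC)cc(Oc3c(OC)cc(OC)cc3OC)cc2OC)c1 | intermediate
21 | 3,4,5-trimethoxyphenylboronic acid | COc1cc(B(O)O)cc(OC)c1OC | starting material
22 | 5-bromo-1,3-dimethoxy-2-(3,4,5-trimethoxyphenoxy)benzene (DE bromide) | COc1cc(Br)cc(OC)c1Oc1cc(OC)c(OC)c(OC)c1 | intermediate
23 | 1-[2,6-dimethoxy-4-(2,4,6-trimethoxyphenoxy)phenoxy]-2-[3,5-dimethoxy-4-(3,4,5-trimethoxyphenoxy)phenoxy]-3,5-dimethoxybenzene | COc1cc(OC)c(Oc2cc(OC)c(Oc3cc(OC)cc(OC)c3Oc3cc(OC)c(Oc4cc(OC)c(OC)c(OC)c4)c(OC)c3)c(OC)c2)c(OC)c1 | intermediate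
24 | 5-[2,6-dihydroxy-4-(2,4,6-trihydroxyphenoxy)phenoxy]-4-[3,5-dihydroxy-4-(3,4,5-trihydroxyphenoxy)phenoxy]benzene-1,3-diol (CNP0227069.0) | Oc1cc(O)c(Oc2cc(O)c(Oc3cc(O)cc(O)c3Oc3cc(O)c(Oc4cc(O)c(O)c(O)c4)c(O)c3)c(O)c2)c(O)c1 | target

**Step count**
Total: 11 steps. Longest linear sequence: 7 steps (steps 4, 5, 6, 7, 8, 10, 11; the branch through steps 1, 2, 3 is equally long).

**Steps most likely to fail**

Step 7. Three processes threaten it: protonation of the C2 aryl anion instead of iodine transfer, electron transfer from the very electron-rich phenoxide to the perfluoroalkyl iodide, and consumption of phenoxide by the hexafluoropropene that the spent donor releases. The fallback uses known chemistry, sets out from AB phenol 13 and comes back at ABC phenol 20. Nucleophilic aromatic substitution of the phenoxide of 13 (K2CO3, DMA, 130 °C) on 2-fluoro-4,6-dimethoxybenzaldehyde F1, taken as a catalogue compound, should give 2-[2,6-dimethoxy-4-(2,4,6-trimethoxyphenoxy)phenoxy]-4,6-dimethoxybenzaldehyde F2. The fluorine is activated by the ortho formyl group, and both methoxy groups are meta to it. Baeyer–Villiger (Dakin-type) oxidation of this electron-rich aldehyde with mCPBA in CH2Cl2 should give 2-[2,6-dimethoxy-4-(2,4,6-trimethoxyphenoxy)phenoxy]-4,6-dimethoxyphenyl formate F3, and methanolysis (K2CO3, MeOH, rt) then gives 20. The formyl carbon marks C2 of ring C, so the oxygen pattern is the same as that set by the aryne route.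

Step 10. The phenoxide of 20 is flanked by a methoxy group and a bulky aryloxy group, so ligand exchange at copper may be slow and the electron-rich bromide 22 may be reduced or left unconverted at 100 °C. The fallback sets out from bromide 22 and phenol 20 and comes back at 23. Bromine–lithium exchange on 22 (n-BuLi, THF, −78 °C), quench with B(Oi-Pr)3 and mild aqueous hydrolysis should give [3,5-dimethoxy-4-(3,4,5-trimethoxyphenoxy)phenyl]boronic acid F4. Chan–Lam–Evans oxidative coupling of F4 with 20 (Cu(OAc)2, pyridine, 4 Å MS, CH2Cl2, dry air, rt) then forms the same C2–O–ring D bond at room temperature, a coupling mode that accepts 2,6-disubstituted phenols when the boronic acid has free ortho positions.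

Step 11. Cleavage of twelve methyl ethers may stop at partly methylated stages, and the free polyphenol (a pyrogallol ring E and several phloroglucinol-type rings) may oxidise during isolation. The fallback sets out from 23 and comes back at 24. After treatment with BBr3 the volatiles are removed and the crude polyphenol is acetylated in the same flask (Ac2O, pyridine, DMAP cat.) to the dodecaacetate of the target F5. This ester is stable to air and silica, so under-demethylated congeners can be removed by chromatography. Acid-catalysed methanolysis (AcCl cat., degassed MeOH, rt) then releases 24 without exposing it to base.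

**Further compounds**
F1 | step 7 | 2-fluoro-4,6-dimethoxybenzaldehyde (purchased) | COc1cc(F)c(C=O)c(OC)c1
F2 | step 7 | 2-[2,6-dimethoxy-4-(2,4,6-trimethoxyphenoxy)phenoxy]-4,6-dimethoxybenzaldehyde | COc1cc(OC)c(C=O)c(Oc2c(OC)cc(Oc3c(OC)cc(OC)cc3OC)cc2OC)c1
F3 | step 7 | 2-[2,6-dimethoxy-4-(2,4,6-trimethoxyphenoxy)phenoxy]-4,6-dimethoxyphenyl formate | COc1cc(OC)c(OC=O)c(Oc2c(OC)cc(Oc3c(OC)cc(OC)cc3OC)cc2OC)c1
F4 | step 10 | [3,5-dimethoxy-4-(3,4,5-trimethoxyphenoxy)phenyl]boronic acid | COc1cc(B(O)O)cc(OC)c1Oc1cc(OC)c(OC)c(OC)c1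
F5 | step 11 | dodecaacetate of the target | CC(=O)Oc1cc(OC(C)=O)c(Oc2cc(OC(C)=O)c(Oc3cc(OC(C)=O)cc(OC(C)=O)c3Oc3cc(OC(C)=O)c(Oc4cc(OC(C)=O)c(OC(C)=O)c(OC(C)=O)c4)c(OC(C)=O)c3)c(OC(C)=O)c2)c(OC(C)=O)c1
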